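**Retrosynthetic overview**
1. The acetate goes on the tertiary C4 alcohol late. The CO2H comes from a terminal CH2OH and the enone C=O from a C1 carbinol.
2. The (Z)-pentenyl chain comes from a Z-selective Wittig reaction on a lactol. This lactol derives from a temporary cis-fused γ-lactone (ring B) that ties the C5 side chain and an oxygen to the same ring face.
3. The C4–chain bond comes from convex-face 1,2-addition of a C8 Grignard reagent to the bicyclic keto-lactone. This places the new oxygen cis to the C5 side chain.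
4. Ring B comes from an invertive Mitsunobu lactonisation. Ring A (the cyclopentenone) comes from ring-closing metathesis of a divinyl precursor.
5. The key C5–C1 bond comes from an Evans syn aldol of a succinate-derived imide with acrolein. Ring order: A first, then B; B is reopened in the Wittig step.

Assumption: the SMILES is read as 8-[(1S,5S)-1-acetoxy-4-oxo-5-[(2Z)-pent-2-en-1-yl]cyclopent-2-en-1-yl]octanoic acid, with acetoxy and pentenyl cis. Ring atoms are called C1 (C=O), C2=C3, C4 (OAc, acid chain) and C5 (pentenyl) throughout.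

**Step 1**
Reactants: 1 4-tert-butoxy-4-oxobutanoic acid (mono-tert-butyl succinate); 2 (4R)-4-benzyl-1,3-oxazolidin-2-one
Product: 4 tert-butyl 4-[(4R)-4-benzyl-2-oxo-1,3-oxazolidin-3-yl]-4-oxobutanoate, via mixed pivalic anhydride 3 (not isolated)
Conditions: t-BuCOCl, Et3N, THF, −20 °C; then LiCl, 2, −20 °C → rt
Reagents that add atoms: pivaloyl chloride, CC(C)(C)C(=O)Cl (acyl group carried by 3 only)
Why: Mixed-anhydride N-acylation: the LiCl-activated oxazolidinone attacks the unhindered succinyl carbonyl of 3 rather than the pivaloyl one, and the tert-butyl ester is inert.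

**Step 2**
Reactants: 4 imide; 5 acrolein (prop-2-enal)
Product: 8 tert-butyl (3R,4S)-3-{[(4R)-4-benzyl-2-oxo-1,3-oxazolidin-3-yl]carbonyl}-4-hydroxyhex-5-enoate, via Z-boron enolate 6 (not isolated), via boron aldolate 7 (not isolated)
Conditions: n-Bu2BOTf, i-Pr2NEt, CH2Cl2, −78 → 0 °C; 5, −78 → 0 °C; then pH 7 buffer, MeOH, 30% H2O2, 0 °C
Reagents that add atoms: di-n-butylboron triflate, CCCCB(CCCC)OS(=O)(=O)C(F)(F)F (boron carried by 6 and 7 only)
Why: Evans syn aldol reaction: only the imide is enolised to the Z-boron enolate, which adds to acrolein through a Zimmerman–Traxler chair on the face away from the benzyl group, so this fragment-joining C5–C1 bond sets C5 (3R here, the C5 centre of the target) and the carbinol C1 (4S) with dr normally above 20:1.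

**Step 3**
Reactants: 8 syn aldol adduct
Product: 9 tert-butyl (3R,4S)-4-hydroxy-3-[methoxy(methyl)carbamoyl]hex-5-enoate
Conditions: MeONHMe·HCl, AlMe3, CH2Cl2, −10 → 0 °C; aq. potassium sodium tartrate
Reagents that add atoms: N,O-dimethylhydroxylamine hydrochloride, CNOC.Cl
Why: Weinreb transamidation: the aluminium amide, anchored on the free β-hydroxyl, attacks only the exocyclic imide carbonyl, the hindered tert-butyl ester is left alone, neither stereocentre is touched and the auxiliary is recovered.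

**Step 4**
Reactants: 9 hydroxy Weinreb amide
Product: 10 tert-butyl (3R,4S)-3-[methoxy(methyl)carbamoyl]-4-(triethylsilyloxy)hex-5-enoate
Conditions: Et3SiCl, imidazole, CH2Cl2, 0 °C → rt
Reagents that add atoms: chlorotriethylsilane, CC[Si](Cl)(CC)CC
Why: Standard silylation of a secondary alcohol, which blocks retro-aldol and alkoxide chemistry in the Grignard step and gives a group that later falls off together with the tert-butyl ester.

**Step 5**
Reactants: 10 silylated Weinreb amide
Product: 12 tert-butyl (3R,4S)-3-(prop-2-enoyl)-4-(triethylsilyloxy)hex-5-enoate, via magnesium hemiaminal 11 (not isolated)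
Conditions: CH2=CHMgBr, THF, −78 → 0 °C; inverse quench into cold sat. aq. NH4Cl
Reagents that add atoms: vinylmagnesium bromide, C=C[Mg]Br
Why: Weinreb ketone synthesis: the chelated hemiaminal 11 survives until the quench so only one vinyl group is delivered, the tert-butyl ester is too hindered to react at or below 0 °C, and the cold inverse quench keeps the freed amine from adding to the enone.

**Step 6**
Reactants: 12 dienone
Product: 13 tert-butyl 2-[(1R,5S)-2-oxo-5-(triethylsilyloxy)cyclopent-3-en-1-yl]acetate (trans)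
Conditions: second-generation Grubbs catalyst RuCl2(=CHPh)(PCy3)(H2IMes) (5 mol %), CH2Cl2 (0.01 M), reflux
Reagents that add atoms: none
Why: Ring-closing metathesis closes ring A between the allylic-ether vinyl group and the acryloyl group with loss of ethene, and the syn aldol relationship becomes trans on the ring without touching either stereocentre.

**Step 7**
Reactants: 13 trans cyclopentenone
Product: 14 2-[(1R,5S)-5-hydroxy-2-oxocyclopent-3-en-1-yl]acetic acid
Conditions: CF3CO2H/CH2Cl2/H2O (10:10:1), 0 °C → rt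
Reagents that add atoms: none
Why: Acidolysis removes the tert-butyl ester (as 2-methylpropene) and the triethylsilyl ether in one operation, and the trans hydroxy acid cannot lactonise, so it is isolated as such.

**Step 8**
Reactants: 14 trans hydroxy acid
Product: 16 (3aR,6aR)-3,3a-dihydro-2H-cyclopenta[b]furan-2,4(6aH)-dione (cis-fused keto-lactone), via alkoxyphosphonium carboxylate 15 (not isolated)
Conditions: PPh3, DIAD, THF (0.02 M), 0 °C → rt
Reagents that add atoms: triphenylphosphine, c1ccc(cc1)P(c1ccccc1)c1ccccc1 (carried by 15 only)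
Why: Intramolecular Mitsunobu reaction: the carboxylate sits on the ring face opposite to the activated C1–O bond, so a 5-exo-tet SN2 displacement inverts C1 (S to R) and can only give the cis-fused γ-lactone ring B, which also locks C5.

**Step 9**
Reactants: 17 8-bromooctan-1-ol
Product: 18 (8-bromooctyloxy)(tert-butyl)dimethylsilane
Conditions: t-BuMe2SiCl, imidazole, CH2Cl2, rt
Reagents that add atoms: tert-butyldimethylsilyl chloride, CC(C)(C)[Si](C)(C)Cl
Why: Standard silylation masks the primary alcohol so that a Grignard reagent can be made from the bromide.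

**Step 10**
Reactants: 18 silyloxy bromide; 16 keto-lactone
Product: 20 (3aR,4S,6aR)-4-[8-(tert-butyldimethylsilyloxy)octyl]-4-hydroxy-3,3a,4,6a-tetrahydro-2H-cyclopenta[b]furan-2-one, via Grignard reagent 19 (not isolated)
Conditions: 18, Mg, THF, 40 °C; 16, LaCl3·2LiCl, THF, −78 °C, then 19 (1.3 equiv), −78 → −40 °C; sat. aq. NH4Cl
Reagents that add atoms: magnesium, [Mg] (carried by 19 only)
Why: Grignard 1,2-addition promoted by LaCl3·2LiCl (little enolisation, no 1,4-addition, ketone far more reactive than lactone at low temperature): the nucleophile enters from the convex face of the cis-bicyclo[3.3.0] system, anti to ring B, which sets C4 as S with the new oxygen cis to the C5 side chain; any shift of the lactone onto the new alkoxide is harmless because both lactones give the same diol after steps 11 and 12.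

**Step 11**
Reactants: 20 hydroxy lactone
Product: 21 (3aR,4S,6aR)-4-[8-(tert-butyldimethylsilyloxy)octyl]-3,3a,4,6a-tetrahydro-2H-cyclopenta[b]furan-2,4-diol (lactol, anomer mixture)
Conditions: i-Bu2AlH (2.5 equiv), CH2Cl2, −78 °C; aq. potassium sodium tartrate
Reagents that add atoms: none
Why: Partial reduction of a γ-lactone: the aluminium lactolate is stable at −78 °C, one equivalent is consumed by the tertiary alcohol, and the silyl ether and ring alkene are inert.

**Step 12**
Reactants: 21 lactol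
Product: 23 (1S,4R,5R)-1-[8-(tert-butyldimethylsilyloxy)octyl]-5-[(2Z)-pent-2-en-1-yl]cyclopent-2-ene-1,4-diol, via open hydroxy aldehyde 22 (not isolated)
Conditions: [Ph3PCH2CH2CH3]Br (5 equiv), NaN(SiMe3)2 (4.8 equiv), THF, 0 °C; then 21, −78 °C → rt
Reagents that add atoms: propyltriphenylphosphonium bromide, CCC[P+](c1ccccc1)(c1ccccc1)c1ccccc1.[Br-]
Why: Wittig reaction of a non-stabilised, lithium-free ylide with the aldehyde tautomer 22 gives the Z-alkene under kinetic control (typically above 95:5), opens ring B and frees the C1 hydroxyl, the excess ylide covering the OH protons.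

**Step 13**
Reactants: 23 ene-diol
Product: 24 (4S,5S)-4-[8-(tert-butyldimethylsilyloxy)octyl]-4-hydroxy-5-[(2Z)-pent-2-en-1-yl]cyclopent-2-en-1-one
Conditions: Dess–Martin periodinane (1.2 equiv), pyridine, CH2Cl2, 0 °C
Reagents that add atoms: none
Why: Dess–Martin oxidation touches only the secondary allylic alcohol because the tertiary one has no carbinol hydrogen, the pyridine buffer protects the acid-sensitive tertiary allylic alcohol, and C5, now α to the ketone, already has what should be the more stable arrangement with the two carbon chains trans.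

**Step 14**
Reactants: 24 hydroxy enone
Product: 25 (1S,5S)-1-[8-(tert-butyldimethylsilyloxy)octyl]-4-oxo-5-[(2Z)-pent-2-en-1-yl]cyclopent-2-en-1-yl acetate
Conditions: Ac2O, 4-(dimethylamino)pyridine, pyridine, CH2Cl2, rt
Reagents that add atoms: acetic anhydride, CC(=O)OC(C)=O
Why: Acylation under nucleophilic catalysis by 4-(dimethylamino)pyridine acetylates the hindered tertiary alcohol with retention because the C–O bond is not broken, and the weak amine bases avoid the alkoxide that retro-aldol ring opening would need.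

**Step 15**
Reactants: 25 silyl ether acetate
Product: 26 (1S,5S)-1-(8-hydroxyoctyl)-4-oxo-5-[(2Z)-pent-2-en-1-yl]cyclopent-2-en-1-yl acetate
Conditions: HF·pyridine, pyridine, THF, 0 °C → rt
Reagents that add atoms: none
Why: Fluoride-mediated desilylation under buffered, mildly acidic conditions removes the primary silyl ether without the basicity that would endanger the β-acetoxy ketone.

**Step 16**
Reactants: 26 primary alcohol
Product: 28 8-[(1S,5S)-1-acetoxy-4-oxo-5-[(2Z)-pent-2-en-1-yl]cyclopent-2-en-1-yl]octanoic acid (target), via aldehyde 27 (not isolated)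
Conditions: TEMPO (2,2,6,6-tetramethylpiperidin-1-oxyl, 20 mol %), PhI(OAc)2 (2.5 equiv), MeCN/pH 7 buffer (1:1), rt
Reagents that add atoms: water, O
Why: Oxoammonium oxidation (TEMPO/PhI(OAc)2) in aqueous medium takes the primary alcohol through aldehyde 27 and its hydrate to the acid under near-neutral conditions that leave the Z-alkene, the enone, the tertiary acetate and C5 alone.

**Compound list**
1 | 4-tert-butoxy-4-oxobutanoic acid | CC(C)(C)OC(=O)CCC(=O)O | starting material
2 | (4R)-4-benzyl-1,3-oxazolidin-2-one | O=C1N[C@H](Cc2ccccc2)CO1 | starting material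
3 | 4-tert-butoxy-4-oxobutanoic pivalic anhydride (not isolated) | CC(C)(C)OC(=O)CCC(=O)OC(=O)C(C)(C)C | intermediate
4 | tert-butyl 4-[(4R)-4-benzyl-2-oxo-1,3-oxazolidin-3-yl]-4-oxobutanoate | CC(C)(C)OC(=O)CCC(=O)N1[C@H](Cc2ccccc2)COC1=O | intermediate
5 | acrolein | C=CC=O | starting material
6 | (Z)-di-n-butylboron enolate of 4 (not isolated) | CC(C)(C)OC(=O)C/C=C(\OB(CCCC)CCCC)N1[C@H](Cc2ccccc2)COC1=O | intermediate
7 | di-n-butylboron aldolate of 8 (not isolated) | CC(C)(C)OC(=O)C[C@H]([C@@H](OB(CCCC)CCCC)C=C)C(=O)N1[C@H](Cc2ccccc2)COC1=O | intermediate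
8 | tert-butyl (3R,4S)-3-{[(4R)-4-benzyl-2-oxo-1,3-oxazolidin-3-yl]carbonyl}-4-hydroxyhex-5-enoate | CC(C)(C)OC(=O)C[C@H]([C@@H](O)C=C)C(=O)N1[C@H](Cc2ccccc2)COC1=O | intermediate
9 | tert-butyl (3R,4S)-4-hydroxy-3-[methoxy(methyl)carbamoyl]hex-5-enoate | CC(C)(C)OC(=O)C[C@H]([C@@H](O)C=C)C(=O)N(C)OC | intermediate
10 | tert-butyl (3R,4S)-3-[methoxy(methyl)carbamoyl]-4-(triethylsilyloxy)hex-5-enoate | CC(C)(C)OC(=O)C[C@H]([C@@H](O[Si](CC)(CC)CC)C=C)C(=O)N(C)OC | intermediate
11 | bromomagnesium hemiaminal from 10 and the vinyl Grignard reagent (not isolated) | CC(C)(C)OC(=O)C[C@H]([C@@H](O[Si](CC)(CC)CC)C=C)C(O[Mg]Br)(C=C)N(C)OC | intermediate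
12 | tert-butyl (3R,4S)-3-(prop-2-enoyl)-4-(triethylsilyloxy)hex-5-enoate | CC(C)(C)OC(=O)C[C@H]([C@@H](O[Si](CC)(CC)CC)C=C)C(=O)C=C | intermediate
13 | tert-butyl 2-[(1R,5S)-2-oxo-5-(triethylsilyloxy)cyclopent-3-en-1-yl]acetate | CC(C)(C)OC(=O)C[C@@H]1[C@@H](O[Si](CC)(CC)CC)C=CC1=O | intermediate
14 | 2-[(1R,5S)-5-hydroxy-2-oxocyclopent-3-en-1-yl]acetic acid | OC(=O)C[C@@H]1[C@@H](O)C=CC1=O | intermediate
15 | alkoxy(triphenyl)phosphonium carboxylate of 14 (not isolated) | [O-]C(=O)C[C@@H]1[C@@H](O[P+](c2ccccc2)(c2ccccc2)c2ccccc2)C=CC1=O | intermediate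
16 | (3aR,6aR)-3,3a-dihydro-2H-cyclopenta[b]furan-2,4(6aH)-dione | O=C1C[C@@H]2[C@H](O1)C=CC2=O | intermediate
17 | 8-bromooctan-1-ol | OCCCCCCCCBr | starting material
18 | (8-bromooctyloxy)(tert-butyl)dimethylsilane | CC(C)(C)[Si](C)(C)OCCCCCCCCBr | intermediate
19 | [8-(tert-butyldimethylsilyloxy)octyl]magnesium bromide (not isolated) | CC(C)(C)[Si](C)(C)OCCCCCCCC[Mg]Br | intermediate
20 | (3aR,4S,6aR)-4-[8-(tert-butyldimethylsilyloxy)octyl]-4-hydroxy-3,3a,4,6a-tetrahydro-2H-cyclopenta[b]furan-2-one | O=C1C[C@@H]2[C@H](O1)C=C[C@]2(CCCCCCCCO[Si](C)(C)C(C)(C)C)O | intermediate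
21 | (3aR,4S,6aR)-4-[8-(tert-butyldimethylsilyloxy)octyl]-3,3a,4,6a-tetrahydro-2H-cyclopenta[b]furan-2,4-diol (anomers) | OC1C[C@@H]2[C@H](O1)C=C[C@]2(CCCCCCCCO[Si](C)(C)C(C)(C)C)O | intermediate
22 | 2-[(1R,2S,5R)-2-[8-(tert-butyldimethylsilyloxy)octyl]-2,5-dihydroxycyclopent-3-en-1-yl]acetaldehyde (not isolated) | O=CC[C@@H]1[C@H](O)C=C[C@]1(CCCCCCCCO[Si](C)(C)C(C)(C)C)O | intermediate
23 | (1S,4R,5R)-1-[8-(tert-butyldimethylsilyloxy)octyl]-5-[(2Z)-pent-2-en-1-yl]cyclopent-2-ene-1,4-diol | CC/C=C\C[C@@H]1[C@H](O)C=C[C@]1(CCCCCCCCO[Si](C)(C)C(C)(C)C)O | intermediate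
24 | (4S,5S)-4-[8-(tert-butyldimethylsilyloxy)octyl]-4-hydroxy-5-[(2Z)-pent-2-en-1-yl]cyclopent-2-en-1-one | CC/C=C\C[C@@H]1C(=O)C=C[C@]1(CCCCCCCCO[Si](C)(C)C(C)(C)C)O | intermediate
25 | (1S,5S)-1-[8-(tert-butyldimethylsilyloxy)octyl]-4-oxo-5-[(2Z)-pent-2-en-1-yl]cyclopent-2-en-1-yl acetate | CC/C=C\C[C@@H]1C(=O)C=C[C@]1(CCCCCCCCO[Si](C)(C)C(C)(C)C)OC(C)=O | intermediate
26 | (1S,5S)-1-(8-hydroxyoctyl)-4-oxo-5-[(2Z)-pent-2-en-1-yl]cyclopent-2-en-1-yl acetate | CC/C=C\C[C@@H]1C(=O)C=C[C@]1(CCCCCCCCO)OC(C)=O | intermediate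
27 | (1S,5S)-4-oxo-1-(8-oxooctyl)-5-[(2Z)-pent-2-en-1-yl]cyclopent-2-en-1-yl acetate (not isolated) | CC/C=C\C[C@@H]1C(=O)C=C[C@]1(CCCCCCCC=O)OC(C)=O | intermediate
28 | 8-[(1S,5S)-1-acetoxy-4-oxo-5-[(2Z)-pent-2-en-1-yl]cyclopent-2-en-1-yl]octanoic acid | CC/C=C\C[C@@H]1C(=O)C=C[C@]1(CCCCCCCC(=O)O)OC(C)=O | target

**Totals:** 16 steps. The longest linear sequence is 15 steps (steps 1–8 and 10–16); step 9 is the side branch.

**Three steps most likely to fail**

**Step 8 (Mitsunobu lactonisation).** The oxyphosphonium 15 lies β to an enolisable ketone and may eliminate instead of cyclising.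
- The fallback sets out from 9 and comes back at 16. It moves the inversion to the acyclic stage, where no ketone is present, so ring B then closes by plain lactonisation with retention.
- 9 with 4-nitrobenzoic acid, PPh3 and DIAD gives the inverted 4-nitrobenzoate F1. K2CO3 in MeOH then frees the anti hydroxy amide F2.
- Et3SiCl/imidazole gives the anti silyl ether F3, and CH2=CHMgBr gives the anti dienone F4.
- Ring closure with RuCl2(=CHPh)(PCy3)(H2IMes) gives the cis cyclopentenone F5.
- CF3CO2H/H2O strips both acid-labile groups, and the cis hydroxy acid closes by itself to 16.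

**Step 10 (Grignard addition to the keto-lactone).** The risks are lactone attack, or enolisation followed by loss of carboxylate.
- The fallback sets out from 13 and comes back at 24. It adds the chain before any lactone exists and uses lactonisation as the stereochemical filter.
- 19 with LaCl3·2LiCl adds to monocyclic 13 anti to the C5 side chain to give the tertiary hydroxy ester F6.
- On warming, the alkoxide of F6 closes onto the tert-butyl ester to give the tertiary lactone F7. Only the epimer with oxygen cis to the side chain can lactonise, so the other epimer is removed by chromatography.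
- i-Bu2AlH gives the tertiary lactol F8, and the same propylidene Wittig reaction gives the pentenyl silyl ether F9.
- Pyridinium tosylate in MeOH at 0 °C removes only the triethylsilyl group to give the C1-epimeric diol F10. Dess–Martin oxidation erases the C1 centre and delivers 24.

**Step 14 (acetylation of the tertiary β-hydroxy ketone).** The reaction may be sluggish, with risk of C5 epimerisation, retro-aldol opening or loss of acetate.
- The fallback sets out from 23 and comes back at 27. It acetylates before the ketone exists.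
- Et3SiCl/imidazole at 0 °C silylates only the secondary alcohol to give the mono-silylated diol F11.
- Ac2O, Et3N and 4-(dimethylamino)pyridine in refluxing CH2Cl2 give the tertiary acetate F12. HF·pyridine then removes both silyl groups to give the diol acetate F13.
- Dess–Martin periodinane (2.5 equiv) oxidises both alcohols to 27, now isolated. NaClO2, NaH2PO4 and 2-methylbut-2-ene in t-BuOH/H2O take 27 to 28.

**Further compounds**
F1 | step 8 | tert-butyl (3R,4R)-3-[methoxy(methyl)carbamoyl]-4-(4-nitrobenzoyloxy)hex-5-enoate | CC(C)(C)OC(=O)C[C@H]([C@H](OC(=O)c1ccc(cc1)[N+](=O)[O-])C=C)C(=O)N(C)OC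
F2 | step 8 | tert-butyl (3R,4R)-4-hydroxy-3-[methoxy(methyl)carbamoyl]hex-5-enoate | CC(C)(C)OC(=O)C[C@H]([C@H](O)C=C)C(=O)N(C)OC
F3 | step 8 | tert-butyl (3R,4R)-3-[methoxy(methyl)carbamoyl]-4-(triethylsilyloxy)hex-5-enoate | CC(C)(C)OC(=O)C[C@H]([C@H](O[Si](CC)(CC)CC)C=C)C(=O)N(C)OC
F4 | step 8 | tert-butyl (3R,4R)-3-(prop-2-enoyl)-4-(triethylsilyloxy)hex-5-enoate | CC(C)(C)OC(=O)C[C@H]([C@H](O[Si](CC)(CC)CC)C=C)C(=O)C=C
F5 | step 8 | tert-butyl 2-[(1R,5R)-2-oxo-5-(triethylsilyloxy)cyclopent-3-en-1-yl]acetate | CC(C)(C)OC(=O)C[C@@H]1[C@H](O[Si](CC)(CC)CC)C=CC1=O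
F6 | step 10 | tert-butyl 2-[(1R,2S,5S)-2-[8-(tert-butyldimethylsilyloxy)octyl]-2-hydroxy-5-(triethylsilyloxy)cyclopent-3-en-1-yl]acetate | CC(C)(C)OC(=O)C[C@@H]1[C@@H](O[Si](CC)(CC)CC)C=C[C@]1(CCCCCCCCO[Si](C)(C)C(C)(C)C)O
F7 | step 10 | (3aR,4S,6aS)-6a-[8-(tert-butyldimethylsilyloxy)octyl]-4-(triethylsilyloxy)-3,3a,4,6a-tetrahydro-2H-cyclopenta[b]furan-2-one | O=C1C[C@@H]2[C@@H](O[Si](CC)(CC)CC)C=C[C@]2(CCCCCCCCO[Si](C)(C)C(C)(C)C)O1
F8 | step 10 | (3aR,4S,6aS)-6a-[8-(tert-butyldimethylsilyloxy)octyl]-4-(triethylsilyloxy)-3,3a,4,6a-tetrahydro-2H-cyclopenta[b]furan-2-ol (anomers) | OC1C[C@@H]2[C@@H](O[Si](CC)(CC)CC)C=C[C@]2(CCCCCCCCO[Si](C)(C)C(C)(C)C)O1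
F9 | step 10 | (1S,4S,5R)-1-[8-(tert-butyldimethylsilyloxy)octyl]-5-[(2Z)-pent-2-en-1-yl]-4-(triethylsilyloxy)cyclopent-2-en-1-ol | CC/C=C\C[C@@H]1[C@@H](O[Si](CC)(CC)CC)C=C[C@]1(CCCCCCCCO[Si](C)(C)C(C)(C)C)O
F10 | step 10 | (1S,4S,5R)-1-[8-(tert-butyldimethylsilyloxy)octyl]-5-[(2Z)-pent-2-en-1-yl]cyclopent-2-ene-1,4-diol | CC/C=C\C[C@@H]1[C@@H](O)C=C[C@]1(CCCCCCCCO[Si](C)(C)C(C)(C)C)O
F11 | step 14 | (1S,4R,5R)-1-[8-(tert-butyldimethylsilyloxy)octyl]-5-[(2Z)-pent-2-en-1-yl]-4-(triethylsilyloxy)cyclopent-2-en-1-ol | CC/C=C\C[C@@H]1[C@H](O[Si](CC)(CC)CC)C=C[C@]1(CCCCCCCCO[Si](C)(C)C(C)(C)C)O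
F12 | step 14 | (1S,4R,5R)-1-[8-(tert-butyldimethylsilyloxy)octyl]-5-[(2Z)-pent-2-en-1-yl]-4-(triethylsilyloxy)cyclopent-2-en-1-yl acetate | CC/C=C\C[C@@H]1[C@H](O[Si](CC)(CC)CC)C=C[C@]1(CCCCCCCCO[Si](C)(C)C(C)(C)C)OC(C)=O
F13 | step 14 | (1S,4R,5R)-4-hydroxy-1-(8-hydroxyoctyl)-5-[(2Z)-pent-2-en-1-yl]cyclopent-2-en-1-yl acetate | CC/C=C\C[C@@H]1[C@H](O)C=C[C@]1(CCCCCCCCO)OC(C)=O
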